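**Plan**
- Retrosynthesis: the two ring B benzyl ethers come off last; ring C is opened at O1–C2 to a 1-(ring A)-3-(ring B)-propane-1,3-dione; the C2–C3 and C1'–C2 bonds are then cut together, C2 leaving as carbon monoxide.
- Enabling feature: C2 of ring C carries O1 and sits at the carboxyl oxidation level between C3 (alpha to the C4 carbonyl) and C1' of ring B, so it maps onto one CO molecule caught between a ketone enolate carbon and an aryl–palladium carbon.
- Forward: the ring B bromide 5 is made from 2,3-dimethoxyphenol (para-quinone, hydroquinone, dibenzyl ether, bromide) and the ring A ketone 7 by double MOM protection; 5, CO and 7 are joined to the C6–C3–C6 chain in one step.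
- Ring C is the only ring formed in the route (acid-mediated O1–C2 closure and dehydration once the MOM groups are lost); hydrogenolysis then frees the 2',5'-hydroquinone.
- Stereochemistry: the target has no stereocentre, so none has to be set.

Key step: step 6

Remark: carbon monoxide is numbered as a compound because it supplies skeletal carbon C2; MOMCl, benzyl bromide and NBS only deliver protecting groups or the halogen and are treated as reagents.

**Step 1**
Reactants: 1 2,3-dimethoxyphenol
Product: 2 2,3-dimethoxy-1,4-benzoquinone
Conditions: Fremy's salt (KSO3)2NO (2.2 equiv), aq. KH2PO4, acetone/H2O, 0 °C to rt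
Reagents that add atoms: potassium nitrosodisulfonate, (KSO3)2NO, [K+].[K+].[O]N(S(=O)(=O)[O-])S(=O)(=O)[O-]
Why: Teuber oxidation, in which the nitrosodisulfonate radical abstracts the phenolic hydrogen, a second equivalent adds through oxygen at the open para carbon C4, and loss of imidodisulfonate should give the para-quinone, as is usual for phenols with a free para position.

**Step 2**
Reactants: 2 2,3-dimethoxy-1,4-benzoquinone
Product: 3 2,3-dimethoxybenzene-1,4-diol
Conditions: Na2S2O4 (excess), EtOAc/H2O, rt, Ar; crude product used at once
Reagents that add atoms: none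
Why: Dithionite reduction of a benzoquinone to its hydroquinone is fast in a two-phase system, and the electron-rich diol is kept under argon to prevent re-oxidation.

**Step 3**
Reactants: 3 2,3-dimethoxybenzene-1,4-diol
Product: 4 1,4-bis(benzyloxy)-2,3-dimethoxybenzene
Conditions: BnBr (2.4 equiv), K2CO3 (3 equiv), degassed DMF, rt to 60 °C, Ar
Reagents that add atoms: benzyl bromide, BrCc1ccccc1
Why: Williamson ether synthesis on both phenoxides, with degassed solvent to suppress base-promoted air oxidation of the hydroquinone back to the quinone.

**Step 4**
Reactants: 4 1,4-bis(benzyloxy)-2,3-dimethoxybenzene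
Product: 5 1-bromo-2,5-bis(benzyloxy)-3,4-dimethoxybenzene
Conditions: NBS (1.05 equiv), MeCN, 0 °C to rt, dark
Reagents that add atoms: N-bromosuccinimide, O=C1CCC(=O)N1Br
Why: Electrophilic aromatic bromination in which the two free ring positions are equivalent (each ortho to a benzyloxy and para to a methoxy group), so only one monobromide can form, and the first bromine deactivates the ring toward a second.

**Step 5**
Reactants: 6 2',6'-dihydroxy-4'-methoxyacetophenone
Product: 7 1-[4-methoxy-2,6-bis(methoxymethoxy)phenyl]ethanone
Conditions: NaH (2.5 equiv), DMF, 0 °C; MOMCl (2.5 equiv), 0 °C to rt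
Reagents that add atoms: chloromethyl methyl ether, COCCl
Why: O-alkylation of the bis(phenoxide) (Williamson-type MOM ether formation), where NaH breaks the hydrogen bonds to the acetyl oxygen that make amine bases sluggish and the phenols are deprotonated long before the methyl ketone.

**Step 6**
Reactants: 5 1-bromo-2,5-bis(benzyloxy)-3,4-dimethoxybenzene; 7 1-[4-methoxy-2,6-bis(methoxymethoxy)phenyl]ethanone (1.3 equiv); 8 carbon monoxide
Product: 9 1-[4-methoxy-2,6-bis(methoxymethoxy)phenyl]-3-[2,5-bis(benzyloxy)-3,4-dimethoxyphenyl]propane-1,3-dione
Conditions: CO (ca. 1.5 equiv, 1–2 bar, sealed two-chamber vessel), Pd(dba)2 (5 mol %), 1,3-bis(diphenylphosphino)propane (dppp, 5 mol %), NaN(SiMe3)2 (2.2 equiv), THF, 80 °C; then aq. NH4Cl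
Reagents that add atoms: carbon monoxide (compound 8), [C-]#[O+]
Why: Zerovalent palladium carrying dppp inserts into the C1'–Br bond of 5, CO migrates in to give an aroyl complex of divalent palladium (forming C1'–C2), the sodium enolate of 7 replaces bromide on the metal, and carbon–carbon reductive elimination forms C2–C3. The closest known reaction type is the palladium-catalysed carbonylative alpha-arylation of aryl methyl ketones with aryl bromides, which delivers 1,3-diketones under these conditions. No ring is closed and no stereocentre is created. The step needs CO insertion to outrun direct arylation of the enolate and needs acylation at carbon, not oxygen: the electron-rich aryl group migrates to CO quickly, the ortho benzyloxy group and the chelating bisphosphine retard direct aryl–enolate reductive elimination, and the palladium-bound enolate couples through carbon. Diketone 9 should be deprotonated by the second equivalent of base as it forms, which shields it from a second acylation, and 7 can enolise only at its methyl group, so no regiochemical question arises. The MOM and benzyl ethers are inert to the amide base and to the catalyst.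

**Step 7**
Reactants: 9 1-[4-methoxy-2,6-bis(methoxymethoxy)phenyl]-3-[2,5-bis(benzyloxy)-3,4-dimethoxyphenyl]propane-1,3-dione
Product: 11 2-[2,5-bis(benzyloxy)-3,4-dimethoxyphenyl]-5-hydroxy-7-methoxy-4H-chromen-4-one, via dihydroxy diketone 10 (not isolated)
Conditions: 3 M HCl in MeOH, reflux
Reagents that add atoms: none
Why: Acetal methanolysis frees the two equivalent ortho phenols of ring A, one of which adds to the ring B carbonyl and loses water (acid-catalysed cyclodehydration of an ortho-hydroxyaryl 1,3-diketone to a flavone); ring A is symmetric so only one flavone can form, and the acid-stable benzyl ether keeps the 2'-oxygen of ring B from competing.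

**Step 8**
Reactants: 11 2-[2,5-bis(benzyloxy)-3,4-dimethoxyphenyl]-5-hydroxy-7-methoxy-4H-chromen-4-one
Product: 12 2-(2,5-dihydroxy-3,4-dimethoxyphenyl)-5-hydroxy-7-methoxy-4H-chromen-4-one
Conditions: H2 (1 atm), 10% Pd/C, EtOAc–MeOH, rt; filtration and work-up under Ar
Reagents that add atoms: none
Why: Catalytic hydrogenolysis of aryl benzyl ethers, under which the conjugated pyranone double bond and the methyl ethers should be untouched at 1 atm and room temperature, with air excluded because the product is a hydroquinone.

**Compound list**
1 | 2,3-dimethoxyphenol | COc1cccc(O)c1OC | starting material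
2 | 2,3-dimethoxy-1,4-benzoquinone | COC1=C(OC)C(=O)C=CC1=O | intermediate
3 | 2,3-dimethoxybenzene-1,4-diol | COc1c(O)ccc(O)c1OC | intermediate
4 | 1,4-bis(benzyloxy)-2,3-dimethoxybenzene | COc1c(OCc2ccccc2)ccc(OCc2ccccc2)c1OC | intermediate
5 | 1-bromo-2,5-bis(benzyloxy)-3,4-dimethoxybenzene | Brc1cc(OCc2ccccc2)c(OC)c(OC)c1OCc1ccccc1 | intermediate
6 | 2',6'-dihydroxy-4'-methoxyacetophenone | CC(=O)c1c(O)cc(OC)cc1O | starting material
7 | 1-[4-methoxy-2,6-bis(methoxymethoxy)phenyl]ethanone | COCOc1cc(OC)cc(OCOC)c1C(C)=O | intermediate
8 | carbon monoxide | [C-]#[O+] | starting material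
9 | 1-[4-methoxy-2,6-bis(methoxymethoxy)phenyl]-3-[2,5-bis(benzyloxy)-3,4-dimethoxyphenyl]propane-1,3-dione | COCOc1cc(OC)cc(OCOC)c1C(=O)CC(=O)c1cc(OCc2ccccc2)c(OC)c(OC)c1OCc1ccccc1 | intermediate
10 | 1-(2,6-dihydroxy-4-methoxyphenyl)-3-[2,5-bis(benzyloxy)-3,4-dimethoxyphenyl]propane-1,3-dione (not isolated) | COc1cc(O)c(C(=O)CC(=O)c2cc(OCc3ccccc3)c(OC)c(OC)c2OCc2ccccc2)c(O)c1 | intermediate
11 | 2-[2,5-bis(benzyloxy)-3,4-dimethoxyphenyl]-5-hydroxy-7-methoxy-4H-chromen-4-one | COc1cc(O)c2c(=O)cc(-c3cc(OCc4ccccc4)c(OC)c(OC)c3OCc3ccccc3)oc2c1 | intermediate
12 | 2-(2,5-dihydroxy-3,4-dimethoxyphenyl)-5-hydroxy-7-methoxy-4H-chromen-4-one | COc1cc(O)c2c(=O)cc(-c3cc(O)c(OC)c(OC)c3O)oc2c1 | target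

**Step count and risks**
Total steps: 8. Longest linear sequence: 7 steps (steps 1, 2, 3, 4, 6, 7, 8); step 5 is the single step of the ring A branch.

Most likely to fail, in order:

Step 6. Oxidative addition into the electron-rich, ortho-substituted bromide may be slow under CO. The enolate may also be arylated directly without CO uptake, or the ketone enolate may self-condense at 80 °C. The fallback replaces the three-component coupling by a crossed Claisen condensation and sets out from 5. Bromine–lithium exchange (n-BuLi, THF, −78 °C) and a CO2 quench should give 2,5-bis(benzyloxy)-3,4-dimethoxybenzoic acid F1. Esterification (MeI, K2CO3, DMF) should give methyl 2,5-bis(benzyloxy)-3,4-dimethoxybenzoate F2. Condensation of F2 with the enolate of 7 (LiN(SiMe3)2, THF, −78 °C to rt) comes back to the route at 9.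

Step 1. The radical oxidant decomposes on storage and in solution, so conversion may stall. The quinone may also degrade in the aqueous medium before extraction. The fallback is an Elbs persulfate oxidation, which hydroxylates the para position at the hydroquinone level and bypasses the quinone. It sets out from 1: K2S2O8 in aq. KOH at 0 °C to rt should give potassium 4-hydroxy-2,3-dimethoxyphenyl sulfate F3. Hydrolysis of F3 in hot dilute HCl under argon comes back to the route at 3.

Step 8. The C2–C3 double bond of the pyranone may be partly saturated on prolonged hydrogenation. The freed hydroquinone may also oxidise in air during filtration and purification. The fallback is a non-reductive Lewis-acid debenzylation and sets out from 11: BCl3 with pentamethylbenzene as cation scavenger in CH2Cl2 at −78 °C, then a methanol quench and an aqueous Na2S2O4 wash under argon. It comes back to the route at 12 and makes no compound outside the compound list (entry F0).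

**Further compounds**
F1 | step 6 | 2,5-bis(benzyloxy)-3,4-dimethoxybenzoic acid | OC(=O)c1cc(OCc2ccccc2)c(OC)c(OC)c1OCc1ccccc1
F2 | step 6 | methyl 2,5-bis(benzyloxy)-3,4-dimethoxybenzoate | COC(=O)c1cc(OCc2ccccc2)c(OC)c(OC)c1OCc1ccccc1
F3 | step 1 | potassium 4-hydroxy-2,3-dimethoxyphenyl sulfate | COc1c(O)ccc(OS(=O)(=O)[O-])c1OC.[K+]
F0 | step 8 | none | none
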